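**Plan**
Cuts: the lactone O–C7 bond; the C20–O bond (back to a C20 methyl, oxidised from the C1 oxygen); ring D at C13–C16 and C8–C15; the inter-ring bond C9–C10; C5–C6.
Forward: ring A enol silane (conjugate vinyl addition), Mukaiyama–Michael union with a ring C keto ester enone, C8 propargylation, ring D by gold Conia-ene, C14 deoxygenation, C15/C16 adjustment, C20 oxygenation, lactone ring, then acetate, free acid and C15 ketone.
Stereochemistry: C5 by catalyst control; C10 by attack anti to the C5 vinyl; C9 by the open Michael transition state; C8 by alkylation anti to the C9 substituent; C13 by the tether; C1 by axial hydride; C16 by hydroxyl-directed exo hydrogenation.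
Enabling feature: C20 is a methyl on quaternary C10 of ring A, three bonds from the equatorial C1 oxygen and gauche to it, so an O1–SiEt2H tether reaches this methyl alone and closes the five-membered ring O1–Si–C20–C10–C1.

Key step: step 18

Remark: locants are those of ent-kaurane (ring A = C1–C5, C10; ring C = C8, C9, C11–C14; ring D = C8, C13–C16; C6 and C7 are the carboxyl carbons on C5 and C8). The target is (1S,5R,8S,9S,10S,13R,16R), with the C17 methyl endo (syn to the C11–C12 bridge).
Remark: β-keto esters 8 and 9 are drawn as enol tautomers; simple conjugate bases formed in the flask (enolates, alkoxides) are not numbered.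

Step 1
Reactants: 1 methyl 2-oxocyclohexane-1-carboxylate
Product: 3 methyl 6-oxocyclohex-1-ene-1-carboxylate, via keto selenide 2 (not isolated)
Conditions: PhSeCl, pyridine, CH2Cl2, 0 °C; then H2O2 (30% aq), 0 °C → rt; used at once
Reagents that add atoms: none
Why: Selenenylation of the enolised β-keto ester followed by selenoxide syn-elimination is the standard entry to this doubly activated enone, which should be used directly because it dimerises on standing.

Step 2
Reactants: 4 2,4,4-trimethylcyclohex-2-en-1-one
Product: 6 (R)-trimethyl[(2,4,4-trimethyl-3-vinylcyclohex-1-en-1-yl)oxy]silane, via aluminium enolate 5 (not isolated)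
Conditions: CH2=CHMgBr + Me2AlCl (gives Me2AlCH=CH2), [Cu(MeCN)4]BF4 (5 mol %), chiral phosphoramidite ligand (10 mol %), Et2O, −30 °C; then TMSOTf, −30 → 0 °C
Reagents that add atoms: dimethyl(vinyl)aluminium C=C[Al](C)C (made in the flask from vinylmagnesium bromide C=C[Mg]Br and dimethylaluminium chloride C[Al](C)Cl); trimethylsilyl trifluoromethanesulfonate C[Si](C)(C)OS(=O)(=O)C(F)(F)F
Why: Copper-catalysed enantioselective conjugate addition of an alkenylalane to a cyclic enone, with the ligand antipode chosen to give the (R)-centre at C5, followed by silyl trapping of the aluminium enolate, should fix the tetrasubstituted C1=C10 enol ether regiospecifically.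

Step 3
Reactants: 6 ring A enol silane; 3 methyl 6-oxocyclohex-1-ene-1-carboxylate
Product: 8 ring A–ring C diketo ester (enol form; C9–C10 bond formed), via silyl enol ether 7 (not isolated)
Conditions: Sc(OTf)3 (10 mol %), CH2Cl2, −78 → −40 °C; then 1 M HCl, THF, 0 °C
Reagents that add atoms: none
Why: Lewis-acid-catalysed Mukaiyama–Michael addition to a chelating alkylidene β-keto ester, in which C10 is attacked anti to the neighbouring C5 vinyl group (quaternary centre trans to C6) and C9 should arise from an open antiperiplanar transition state with the C9–H in the crowded sector between C1 and C5 (Si face of C10 onto the Re face of C9).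

Step 4
Reactants: 8 diketo ester
Product: 9 1-hydroxy keto ester (equatorial 1-OH cis to the C20 methyl)
Conditions: NaH (1.05 equiv), THF, 0 °C; then LiBH4, 0 °C → rt; aq NH4Cl
Reagents that add atoms: none
Why: Chemoselective borohydride reduction under enolate protection: the β-keto ester is held as its sodium enolate, so hydride reduces only the C1 ketone, entering axially on the face away from the axial C20 methyl to give the equatorial alcohol, and the adduct can then no longer revert by retro-Michael cleavage.

Step 5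
Reactants: 9 1-hydroxy keto ester
Product: 10 C8-propargyl keto ester (propargyl trans to the ring A substituent on C9)
Conditions: propargyl bromide, K2CO3, acetone, rt
Reagents that add atoms: propargyl bromide C#CCBr
Why: C-Alkylation of a cyclic β-keto ester enolate, where the electrophile should enter C8 anti to the bulky C9 substituent, places C15 trans and the C7 ester cis to C10.

Step 6
Reactants: 10 C8-propargyl keto ester
Product: 12 C6 carboxylic acid, via C6 aldehyde 11 (not isolated)
Conditions: OsO4 (2 mol %), NaIO4, 2,6-lutidine, dioxane/H2O, rt; then NaClO2, NaH2PO4, 2-methyl-2-butene, t-BuOH/H2O, 0 °C → rt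
Reagents that add atoms: OsO4 (osmium tetroxide, catalytic oxygen carrier) O=[Os](=O)(=O)=O; NaIO4 (sodium periodate) [Na+].[O-]I(=O)(=O)=O; NaClO2 (sodium chlorite) [Na+].[O-]Cl=O
Why: Lemieux–Johnson cleavage of the vinyl group spares the alkyne, and Pinnick oxidation takes the aldehyde to the acid under buffered conditions that should not epimerise C5, whose equatorial carbonyl is also the stable epimer.

Step 7
Reactants: 12 C6 carboxylic acid
Product: 13 C6 tert-butyl ester
Conditions: Me2NCH(Ot-Bu)2, toluene, 80 °C
Reagents that add atoms: N,N-dimethylformamide di-tert-butyl acetal CN(C)C(OC(C)(C)C)OC(C)(C)C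
Why: Esterification by O-alkylation of the carboxylate is insensitive to the hindrance at C5 and leaves the 1-hydroxyl untouched, and the tert-butyl ester later resists alkoxide attack.

Step 8
Reactants: 13 C6 tert-butyl ester
Product: 14 1-O-TBS ether with C13=C14 TBS enol ether
Conditions: TBSOTf (2.5 equiv), Et3N, CH2Cl2, −78 → 0 °C
Reagents that add atoms: tert-butyldimethylsilyl trifluoromethanesulfonate CC(C)(C)[Si](C)(C)OS(=O)(=O)C(F)(F)F
Why: Soft enolisation with silyl triflate and amine, in which the C14 ketone can enolise only toward C13 because C8 is quaternary, and the C1 hydroxyl is silylated in the same operation.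

Step 9
Reactants: 14 bis-silyl compound
Product: 15 tricyclic 14-ketone (bicyclo[3.2.1]octane with 16-methylene; 1-OTBS)
Conditions: [(Ph3P)AuCl] (10 mol %), AgBF4 (10 mol %), toluene/MeOH (10:1), rt → 40 °C
Reagents that add atoms: none
Why: Gold-catalysed 5-exo-dig Conia-ene cyclisation of a silyl enol ether onto a terminal alkyne forms C13–C16 and ring D, and C13 can bond only on the face that carries the propargyl group, so its configuration follows from C8.

Step 10
Reactants: 15 tricyclic 14-ketone
Product: 16 14-alcohol (OH anti to the C15–C16 bridge)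
Conditions: NaBH4, MeOH/CH2Cl2, 0 °C
Reagents that add atoms: none
Why: Borohydride reduction of the strained bridging ketone, with hydride expected over ring D away from the axial C10 substituent; the new centre is removed two steps later, so its configuration is immaterial.

Step 11
Reactants: 16 14-alcohol
Product: 18 14-O-(S-methyl xanthate), via potassium xanthate 17 (not isolated)
Conditions: KN(SiMe3)2, THF, −78 °C; CS2; then MeI, −78 → 0 °C
Reagents that add atoms: carbon disulfide S=C=S; iodomethane CI
Why: Xanthate formation (first half of the Barton–McCombie deoxygenation) through the alkoxide at low temperature, where the small electrophile CS2 should trap the hindered alkoxide before retro-aldol cleavage toward the C7 ester can occur.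

Step 12
Reactants: 18 xanthate
Product: 19 14-deoxy compound (C14 and C15 both CH2; 16-methylene)
Conditions: Bu3SnH, AIBN (cat.), toluene, 100 °C
Reagents that add atoms: none
Why: Barton–McCombie radical deoxygenation, in which the secondary C14 radical has no favourable rearrangement (closure onto C16 could reopen only to a cyclobutane) and is reduced by the stannane.

Step 13
Reactants: 19 14-deoxy compound
Product: 20 15-exo allylic alcohol
Conditions: SeO2 (0.5 equiv), t-BuOOH (3 equiv), CH2Cl2, 0 °C → rt
Reagents that add atoms: SeO2 (selenium dioxide) O=[Se]=O; tert-butyl hydroperoxide CC(C)(C)OO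
Why: Selenium dioxide allylic oxidation (ene reaction, then 2,3-sigmatropic shift) can use only the C15 methylene because C13 is a bridgehead, and oxygen should be delivered to the open exo face of ring D (anti to the C9–C11–C12 bridge).

Step 14
Reactants: 20 15-exo allylic alcohol
Product: 21 15-hydroxy 16R-methyl compound (C17 endo)
Conditions: H2 (1 atm), [Ir(cod)(PCy3)(py)]PF6 (5 mol %), CH2Cl2, rt
Reagents that add atoms: none
Why: Hydroxyl-directed homogeneous hydrogenation adds hydrogen to C16 from the exo face shared with the 15-hydroxyl, which is also the less hindered face, and so places the methyl endo as in the target.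

Step 15
Reactants: 21 15-alcohol
Product: 22 15-O-methoxymethyl ether
Conditions: MOMCl, i-Pr2NEt, n-Bu4NI (cat.), CH2Cl2, 40 °C
Reagents that add atoms: chloromethyl methyl ether COCCl
Why: Acetal protection under amine base (no free alkoxide, hence no retro-aldol toward the C7 ester) masks the only other hydroxyl so that a single Si–H tether can be installed later.

Step 16
Reactants: 22 15-O-MOM ether
Product: 23 1-alcohol
Conditions: HF·pyridine, pyridine, THF, 0 °C → rt
Reagents that add atoms: none
Why: Fluoride cleavage of the silyl ether under buffered, non-basic conditions frees the C1 hydroxyl without forming a C1 alkoxide that could lactonise onto the C7 ester, while the acetal and both esters are inert.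

Step 17
Reactants: 23 1-alcohol
Product: 24 1-O-diethyl(hydrido)silyl ether
Conditions: Et2SiH2 (1.5 equiv), [Ir(cod)OMe]2 (0.5 mol %), THF, rt; volatiles removed, used crude
Reagents that add atoms: diethylsilane CC[SiH2]CC
Why: Iridium-catalysed dehydrogenative O-silylation of a secondary alcohol with a dihydrosilane should stop at the mono-alkoxy hydrosilane, because the neopentyl carbinol disfavours a second alcoholysis.

Step 18
Reactants: 24 1-O-diethyl(hydrido)silyl ether
Product: 25 oxasilolane (ring O1–SiEt2–C20–C10–C1)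
Conditions: [Ir(cod)OMe]2 (2 mol %), 3,4,7,8-tetramethyl-1,10-phenanthroline (5 mol %), norbornene (1.2 equiv), THF, 120 °C (sealed tube)
Reagents that add atoms: none
Why: The iridium methoxide/phenanthroline catalyst adds the Si–H bond, norbornene takes up the hydrogen, and the iridium silyl species cleaves a C–H bond of the C20 methyl through a six-membered iridacycle (Ir–Si–O–C1–C10–C20) before C–Si reductive elimination. The closest known reaction type is the hydroxyl-directed iridium-catalysed γ-C(sp3)–H silylation of (hydrido)silyl ethers of secondary alcohols, including methyl groups on a quaternary carbon next to the carbinol in terpenoids. The single new ring, the 1-oxa-2-silacyclopentane, closes by intramolecular dehydrogenative C–Si coupling and is cis-fused to ring A (equatorial O1, axial C20, O–C1–C10–C20 gauche). No stereocentre is created, since C20 becomes a methylene and silicon carries two ethyl groups. The step needs site selectivity for C20 over the other γ C–H bonds (C3–H2, C9–H) and must avoid carbonyl or alkene hydrosilylation. The first follows from the tether length and the catalyst's preference for primary C–H bonds (C20 is the only methyl within reach), the second from 24 having no ketone or alkene (C15 is an acetal-protected alcohol and esters are not reduced).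

Step 19
Reactants: 25 oxasilolane
Product: 26 1,20-diol
Conditions: H2O2 (30% aq), KHCO3, THF/MeOH (1:1), 50 °C
Reagents that add atoms: hydrogen peroxide OO
Why: Tamao–Fleming oxidation of the alkoxy-activated C–Si bond gives the primary C20 alcohol and releases the C1 hydroxyl.

Step 20
Reactants: 26 1,20-diol
Product: 27 7,20-lactone 1-alcohol
Conditions: K2CO3 (0.3 equiv), MeOH, 0 °C → rt
Reagents that add atoms: none
Why: Base-mediated lactonisation (intramolecular transesterification) in which the unhindered primary C20 alkoxide should attack the C7 methyl ester through a six-membered transition state far faster than the neopentyl C1 hydroxyl, while the tert-butyl ester at C6 resists the alternative five-membered lactone.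

Step 21
Reactants: 27 7,20-lactone 1-alcohol
Product: 28 1-acetate
Conditions: Ac2O, DMAP, pyridine, CH2Cl2, rt → 40 °C
Reagents that add atoms: acetic anhydride CC(=O)OC(C)=O
Why: DMAP-catalysed acylation of the equatorial secondary alcohol, the only free hydroxyl.

Step 22
Reactants: 28 1-acetate
Product: 29 15-hydroxy C6 acid
Conditions: TFA/CH2Cl2/H2O (10:10:1), 0 °C → rt
Reagents that add atoms: none
Why: Acidolysis cleaves the tert-butyl ester (as isobutene) and hydrolyses the methoxymethyl acetal, while the acetate and the lactone survive and no ketone is yet present that could epimerise C16.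

Step 23
Reactants: 29 15-hydroxy C6 acid
Product: 30 target, CNP0161834.1
Conditions: Dess–Martin periodinane, CH2Cl2, rt
Reagents that add atoms: none
Why: Dess–Martin oxidation of the hindered secondary alcohol under neutral conditions gives the C15 ketone without enolisation, so the kinetically set endo methyl at C16 is retained.

**Compound list**
1 | methyl 2-oxocyclohexane-1-carboxylate | COC(=O)C1CCCCC1=O | starting material
2 | methyl 2-oxo-1-(phenylselanyl)cyclohexane-1-carboxylate (racemic) | COC(=O)C1([Se]c2ccccc2)CCCCC1=O | intermediate (not isolated)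
3 | methyl 6-oxocyclohex-1-ene-1-carboxylate | COC(=O)C1=CCCCC1=O | intermediate
4 | 2,4,4-trimethylcyclohex-2-en-1-one | CC1=CC(C)(C)CCC1=O | starting material
5 | dimethylaluminium (R)-2,4,4-trimethyl-3-vinylcyclohex-1-en-1-olate | C[Al](C)OC1=C(C)[C@H](C=C)C(C)(C)CC1 | intermediate (not isolated)
6 | (R)-trimethyl[(2,4,4-trimethyl-3-vinylcyclohex-1-en-1-yl)oxy]silane | C[Si](C)(C)OC1=C(C)[C@H](C=C)C(C)(C)CC1 | intermediate
7 | C14 trimethylsilyl enol ether of 8 | O=C1CCC(C)(C)[C@@H](C=C)[C@]1(C)[C@@H]2CCCC(O[Si](C)(C)C)=C2C(=O)OC | intermediate (not isolated)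
8 | methyl 2-hydroxy-6-(1,3,3-trimethyl-6-oxo-2-vinylcyclohexyl)cyclohex-1-ene-1-carboxylate (enol form; C5, C9, C10 as in 30) | O=C1CCC(C)(C)[C@@H](C=C)[C@]1(C)[C@@H]2CCCC(O)=C2C(=O)OC | intermediate
9 | 1-hydroxy analogue of 8 (equatorial OH cis to C20) | O[C@H]1CCC(C)(C)[C@@H](C=C)[C@]1(C)[C@@H]2CCCC(O)=C2C(=O)OC | intermediate
10 | C8-propargyl 14-keto 7-methyl ester (propargyl trans to C10) | O[C@H]1CCC(C)(C)[C@@H](C=C)[C@]1(C)[C@@H]2CCCC(=O)[C@@]2(C(=O)OC)CC#C | intermediate
11 | C6 aldehyde of 10 | O[C@H]1CCC(C)(C)[C@@H](C=O)[C@]1(C)[C@@H]2CCCC(=O)[C@@]2(C(=O)OC)CC#C | intermediate (not isolated)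
12 | C6 carboxylic acid | O[C@H]1CCC(C)(C)[C@@H](C(=O)O)[C@]1(C)[C@@H]2CCCC(=O)[C@@]2(C(=O)OC)CC#C | intermediate
13 | C6 tert-butyl ester | O[C@H]1CCC(C)(C)[C@@H](C(=O)OC(C)(C)C)[C@]1(C)[C@@H]2CCCC(=O)[C@@]2(C(=O)OC)CC#C | intermediate
14 | 1-O-TBS ether, C13=C14 TBS enol ether | CC(C)(C)[Si](C)(C)O[C@H]1CCC(C)(C)[C@@H](C(=O)OC(C)(C)C)[C@]1(C)[C@@H]2CCC=C(O[Si](C)(C)C(C)(C)C)[C@@]2(C(=O)OC)CC#C | intermediate
15 | 1-OTBS 14-oxo-16-methylene tricycle (ring D closed) | CC(C)(C)[Si](C)(C)O[C@H]1CCC(C)(C)[C@@H](C(=O)OC(C)(C)C)[C@]1(C)[C@@H]2CC[C@@H]3C(=O)[C@@]2(C(=O)OC)CC3=C | intermediate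
16 | 14-alcohol (OH anti to the C15–C16 bridge) | CC(C)(C)[Si](C)(C)O[C@H]1CCC(C)(C)[C@@H](C(=O)OC(C)(C)C)[C@]1(C)[C@@H]2CC[C@@H]3[C@H](O)[C@@]2(C(=O)OC)CC3=C | intermediate
17 | potassium 14-O-xanthate | CC(C)(C)[Si](C)(C)O[C@H]1CCC(C)(C)[C@@H](C(=O)OC(C)(C)C)[C@]1(C)[C@@H]2CC[C@@H]3[C@H](OC(=S)[S-])[C@@]2(C(=O)OC)CC3=C.[K+] | intermediate (not isolated)
18 | 14-O-(S-methyl xanthate) | CC(C)(C)[Si](C)(C)O[C@H]1CCC(C)(C)[C@@H](C(=O)OC(C)(C)C)[C@]1(C)[C@@H]2CC[C@@H]3[C@H](OC(=S)SC)[C@@]2(C(=O)OC)CC3=C | intermediate
19 | 14-deoxy 16-methylene compound | CC(C)(C)[Si](C)(C)O[C@H]1CCC(C)(C)[C@@H](C(=O)OC(C)(C)C)[C@]1(C)[C@@H]2CC[C@@H]3C[C@@]2(C(=O)OC)CC3=C | intermediate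
20 | 15-exo-hydroxy 16-methylene compound | CC(C)(C)[Si](C)(C)O[C@H]1CCC(C)(C)[C@@H](C(=O)OC(C)(C)C)[C@]1(C)[C@@H]2CC[C@@H]3C[C@@]2(C(=O)OC)[C@@H](O)C3=C | intermediate
21 | 15-hydroxy 16R-methyl compound | CC(C)(C)[Si](C)(C)O[C@H]1CCC(C)(C)[C@@H](C(=O)OC(C)(C)C)[C@]1(C)[C@@H]2CC[C@@H]3C[C@@]2(C(=O)OC)[C@@H](O)[C@@H]3C | intermediate
22 | 15-O-MOM 1-O-TBS compound | CC(C)(C)[Si](C)(C)O[C@H]1CCC(C)(C)[C@@H](C(=O)OC(C)(C)C)[C@]1(C)[C@@H]2CC[C@@H]3C[C@@]2(C(=O)OC)[C@@H](OCOC)[C@@H]3C | intermediate
23 | 15-O-MOM 1-alcohol (20-methyl seco diester) | O[C@H]1CCC(C)(C)[C@@H](C(=O)OC(C)(C)C)[C@]1(C)[C@@H]2CC[C@@H]3C[C@@]2(C(=O)OC)[C@@H](OCOC)[C@@H]3C | intermediate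
24 | 1-O-diethyl(hydrido)silyl ether | CC[SiH](CC)O[C@H]1CCC(C)(C)[C@@H](C(=O)OC(C)(C)C)[C@]1(C)[C@@H]2CC[C@@H]3C[C@@]2(C(=O)OC)[C@@H](OCOC)[C@@H]3C | intermediate
25 | C1–O–SiEt2–C20 oxasilolane | CC[Si]5(CC)O[C@H]1CCC(C)(C)[C@@H](C(=O)OC(C)(C)C)[C@]1(C5)[C@@H]2CC[C@@H]3C[C@@]2(C(=O)OC)[C@@H](OCOC)[C@@H]3C | intermediate
26 | 1,20-diol | O[C@H]1CCC(C)(C)[C@@H](C(=O)OC(C)(C)C)[C@]1(CO)[C@@H]2CC[C@@H]3C[C@@]2(C(=O)OC)[C@@H](OCOC)[C@@H]3C | intermediate
27 | 7,20-lactone 1-alcohol | O[C@H]1CCC(C)(C)[C@@H](C(=O)OC(C)(C)C)[C@]1(CO4)[C@@H]2CC[C@@H]3C[C@@]2(C4=O)[C@@H](OCOC)[C@@H]3C | intermediate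
28 | 7,20-lactone 1-acetate | CC(=O)O[C@H]1CCC(C)(C)[C@@H](C(=O)OC(C)(C)C)[C@]1(CO4)[C@@H]2CC[C@@H]3C[C@@]2(C4=O)[C@@H](OCOC)[C@@H]3C | intermediate
29 | 1-acetoxy 15-hydroxy C6 acid | CC(=O)O[C@H]1CCC(C)(C)[C@@H](C(=O)O)[C@]1(CO4)[C@@H]2CC[C@@H]3C[C@@]2(C4=O)[C@@H](O)[C@@H]3C | intermediate
30 | CNP0161834.1 (1-acetoxy-15-oxo-6,7-seco-ent-kauran-7,20-olid-6-oic acid) | CC(=O)O[C@H]1CCC(C)(C)[C@@H](C(=O)O)[C@@]12COC(=O)[C@@]13C[C@@H](CC[C@H]12)[C@@H](C)C3=O | target

**Count and risks**
Total: 23 steps. Longest linear sequence: 22 steps (4 to 30, steps 2–23); step 1 is the only side branch.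

Step 2. The copper-catalysed vinyl transfer to an enone that is both α-methylated and flanked by a quaternary carbon may be slow, and ligand-free background addition may then erode the enantioselectivity. The fallback moves the methyl introduction behind the asymmetric step. The same alane addition is run on commercial 4,4-dimethylcyclohex-2-en-1-one F1, an α-unsubstituted enone of the type for which this catalysis is established, taken in place of 4. The aluminium enolate is trapped as (S)-[(4,4-dimethyl-3-vinylcyclohex-1-en-1-yl)oxy]trimethylsilane F2. MeLi in THF releases the lithium enolate regiospecifically and MeI methylates C10 to give trans-2,4,4-trimethyl-3-vinylcyclohexan-1-one F3. Equilibrating silylation (TMSCl, NaI, Et3N, MeCN) then gives the tetrasubstituted enol silane. The fallback leaves the route at 4 and returns at 6.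

Step 3. The two open transition states may differ little in energy, so facial discrimination at C9 may be poor, and the C9 epimers cannot be equilibrated afterwards. The fallback erases and resets C9. The epimer mixture 8 is selenenylated (PhSeCl, pyridine) to the C8-phenylselanyl keto ester F4 and oxidised (H2O2) to the C8=C9 enone F5. Ligand-controlled conjugate reduction with a copper hydride (CuCl, NaOt-Bu, p-tol-BINAP, polymethylhydrosiloxane, toluene, 0 °C; acidic work-up) then delivers hydride to C9 under catalyst control. The fallback sets out from 8 and returns to 8.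

Step 18. C–H cleavage at the congested axial methyl, which is syn-axial to a C4 methyl, may be slow, so that redistribution or hydrolysis of the silyl ether consumes 24 first. The fallback is oxime-directed palladium-catalysed C–H acetoxylation. Alcohol 23 is oxidised (Dess–Martin periodinane) to the C1 ketone F6 and condensed with NH2OH·HCl/NaOAc to the (E)-oxime F7, whose OH lies away from C10. Pd(OAc)2/PhI(OAc)2 in AcOH/Ac2O at 80 °C should acetoxylate the C20 methyl through a five-membered palladacycle, giving the 20-acetoxy O-acetyl oxime F8. Bisulfite hydrolysis gives the 20-acetoxy ketone F9, and NaBH4 (axial delivery, as in step 4) gives the 20-acetoxy 1-alcohol F10. K2CO3 in MeOH then removes the acetate and lactonises. The fallback sets out from 23 and returns at 27.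

**Further compounds**
F1 | step 2 | 4,4-dimethylcyclohex-2-en-1-one | CC1(C)CCC(=O)C=C1
F2 | step 2 | (S)-[(4,4-dimethyl-3-vinylcyclohex-1-en-1-yl)oxy]trimethylsilane | C[Si](C)(C)OC1=C[C@H](C=C)C(C)(C)CC1
F3 | step 2 | trans-2,4,4-trimethyl-3-vinylcyclohexan-1-one (vinyl centre as in 6) | O=C1CCC(C)(C)[C@@H](C=C)[C@@H]1C
F4 | step 3 | C8-phenylselanyl derivative of 8 (mixture at C8 and C9) | O=C1CCC(C)(C)[C@@H](C=C)[C@]1(C)C2CCCC(=O)C2([Se]c3ccccc3)C(=O)OC
F5 | step 3 | C8=C9 enone: methyl 6-oxo-2-(1,3,3-trimethyl-6-oxo-2-vinylcyclohexyl)cyclohex-1-ene-1-carboxylate | O=C1CCC(C)(C)[C@@H](C=C)[C@]1(C)C2=C(C(=O)OC)C(=O)CCC2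
F6 | step 18 | C1 ketone of 23 | O=C1CCC(C)(C)[C@@H](C(=O)OC(C)(C)C)[C@]1(C)[C@@H]2CC[C@@H]3C[C@@]2(C(=O)OC)[C@@H](OCOC)[C@@H]3C
F7 | step 18 | (E)-C1 oxime | O/N=C1\CCC(C)(C)[C@@H](C(=O)OC(C)(C)C)[C@]1(C)[C@@H]2CC[C@@H]3C[C@@]2(C(=O)OC)[C@@H](OCOC)[C@@H]3C
F8 | step 18 | 20-acetoxy (E)-C1 O-acetyl oxime | CC(=O)O/N=C1\CCC(C)(C)[C@@H](C(=O)OC(C)(C)C)[C@]1(COC(C)=O)[C@@H]2CC[C@@H]3C[C@@]2(C(=O)OC)[C@@H](OCOC)[C@@H]3C
F9 | step 18 | 20-acetoxy C1 ketone | O=C1CCC(C)(C)[C@@H](C(=O)OC(C)(C)C)[C@]1(COC(C)=O)[C@@H]2CC[C@@H]3C[C@@]2(C(=O)OC)[C@@H](OCOC)[C@@H]3C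
F10 | step 18 | 20-acetoxy 1-alcohol | O[C@H]1CCC(C)(C)[C@@H](C(=O)OC(C)(C)C)[C@]1(COC(C)=O)[C@@H]2CC[C@@H]3C[C@@]2(C(=O)OC)[C@@H](OCOC)[C@@H]3C
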